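**Plan**
- Hardest: the C3–O bond and the trans C2/C3 pair must be made while an oxidation- and acid-prone prenyl alkene sits at C8. Ring A also needs OMe/OH/prenyl at C5/C7/C8 with no 6/8 ambiguity.
- Cuts: C3–O goes back to C3–B and then to the C3=C4 alkene of a flav-3-ene. Next, O1–C2 and C4–C4a are cut together (resorcinol + cinnamaldehyde), and last the C8–CH2 bond of the prenyl group.
- Enabling feature 1: ring A without C4 is 5-methoxy-2-prenylresorcinol, which has a mirror plane through C8 and C5. O1/O7 and C4a/C6 are therefore equivalent pairs, and ring C can form in one way only.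
- Enabling feature 2: in the flav-3-ene, C2 is the sp3 end of the array O1–C2–C3=C4–C4a=C8a. Light opens ring C to an achiral o-quinone methide that recloses thermally, so C2 racemises on demand. The borylated product has no C3=C4 and is inert to that light.
- Forward: ring A is prenylated first and ring C is closed racemic by condensation/oxa-6π electrocyclisation. A light-driven dynamic kinetic resolution by Cu-catalysed protoboration follows, then C–B oxidation and desilylation.
- Stereochemistry: C2 comes from catalyst selection out of the racemising pool, C3 from syn Cu–B addition anti to the C2 aryl group, and C–B becomes C–O with retention.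

Key step: step 8

Assumption: (R,R)-Ph-BPE is taken as the ligand enantiomer matched to (2S)-13. If the sense of induction is the opposite, (S,S)-Ph-BPE is used and nothing else changes.

**Step 1**
Reactants: 1 5-methoxyresorcinol (3,5-dihydroxyanisole)
Product: 2 1-methoxy-3,5-bis(methoxymethoxy)benzene
Conditions: MOMCl (2.4 equiv), i-Pr2NEt, CH2Cl2, 0 °C to rt
Reagents that add atoms: chloromethyl methyl ether (MOMCl), COCCl
Why: Standard O-alkylation of both phenols (acetal protection) should proceed cleanly, and the two MOM groups later serve as the chelating directors for the metalation in step 2.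

**Step 2**
Reactants: 2 1-methoxy-3,5-bis(methoxymethoxy)benzene; 3 prenyl bromide (1-bromo-3-methylbut-2-ene)
Product: 5 5-methoxy-1,3-bis(methoxymethoxy)-2-(3-methylbut-2-en-1-yl)benzene, via aryllithium 4 (not isolated)
Conditions: n-BuLi (1.1 equiv), THF, 0 °C; then 3, −78 °C to rt
Reagents that add atoms: n-butyllithium, [Li]CCCC (Li of 4 only)
Why: Directed ortho-metalation should remove the ring proton flanked by the two chelating OMOM groups (a stronger cooperative pair than OMOM/OMe), and SN2 attack of aryllithium 4 on the primary allylic bromide places the linear prenyl group on the mirror plane of the ring.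

**Step 3**
Reactants: 5 5-methoxy-1,3-bis(methoxymethoxy)-2-(3-methylbut-2-en-1-yl)benzene
Product: 6 5-methoxy-2-(3-methylbut-2-en-1-yl)benzene-1,3-diol
Conditions: HCl (0.5 M in MeOH), 40 °C, stopped at full conversion
Reagents that add atoms: none
Why: Acid-catalysed transacetalisation cleaves phenolic MOM ethers under conditions mild enough that Markovnikov addition of the flanking phenols to the prenyl alkene should remain slow.

**Step 4**
Reactants: 7 4-hydroxybenzaldehyde
Product: 8 4-(triisopropylsilyloxy)benzaldehyde
Conditions: TIPSCl, imidazole, DMF, rt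
Reagents that add atoms: chlorotriisopropylsilane (TIPSCl), CC(C)[Si](Cl)(C(C)C)C(C)C
Why: Routine silylation of a phenol, with the bulky TIPS ether chosen because it should outlast warm weak acid (step 6), catalytic alkoxide and perborate (step 8) yet fall to fluoride.

**Step 5**
Reactants: 8 4-(triisopropylsilyloxy)benzaldehyde; 9 (triphenylphosphoranylidene)acetaldehyde
Product: 10 (E)-3-[4-(triisopropylsilyloxy)phenyl]prop-2-enal
Conditions: 9 (1.0 equiv), toluene, 80 °C
Reagents that add atoms: none
Why: Wittig olefination with a stabilised formyl ylide should give the (E)-enal, and the use of one equivalent of ylide limits a second homologation.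

**Step 6**
Reactants: 6 5-methoxy-2-(3-methylbut-2-en-1-yl)benzene-1,3-diol (1.3 equiv); 10 (E)-3-[4-(triisopropylsilyloxy)phenyl]prop-2-enal
Product: 12 (±)-5-methoxy-8-(3-methylbut-2-en-1-yl)-2-[4-(triisopropylsilyloxy)phenyl]-2H-chromen-7-ol, via o-quinone methide 11 (not isolated)
Conditions: C6F5B(OH)2 (20 mol %), Ph2P(O)OH (20 mol %), 4 Å MS, toluene, 90 °C
Reagents that add atoms: none
Why: Boronic-acid-templated ortho-hydroxyalkylation delivers the aldehyde carbon of 10 (1,2- and not 1,4-attack) to the ring carbon next to a phenol, loss of water gives o-quinone methide 11 and a thermal oxa-6π electrocyclisation closes ring C, and because 6 has a mirror plane both possible sites give the same constitution (prenyl at C8, OH at C7, OMe at C5), with C2 formed racemic on purpose.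

**Step 7**
Reactants: 12 (±)-5-methoxy-8-(3-methylbut-2-en-1-yl)-2-[4-(triisopropylsilyloxy)phenyl]-2H-chromen-7-ol
Product: 13 (±)-5-methoxy-8-(3-methylbut-2-en-1-yl)-7-(triisopropylsilyloxy)-2-[4-(triisopropylsilyloxy)phenyl]-2H-chromene
Conditions: TIPSCl, imidazole, DMAP (cat.), DMF, 40 °C
Reagents that add atoms: chlorotriisopropylsilane (TIPSCl), CC(C)[Si](Cl)(C(C)C)C(C)C
Why: Routine silylation masks the acidic 7-OH, which would otherwise quench the catalytic alkoxide and the benzylic copper intermediate of step 8.

**Step 8**
Reactants: 13 (±)-5-methoxy-8-(3-methylbut-2-en-1-yl)-7-(triisopropylsilyloxy)-2-[4-(triisopropylsilyloxy)phenyl]-2H-chromene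
Product: 16 (2R,3S)-5-methoxy-8-(3-methylbut-2-en-1-yl)-7-(triisopropylsilyloxy)-2-[4-(triisopropylsilyloxy)phenyl]chroman-3-ol, via ring-opened o-quinone methide 14 (not isolated), via trans-3-boronate 15 (not isolated)
Conditions: CuCl (5 mol %), (R,R)-Ph-BPE (6 mol %), NaOt-Bu (10 mol %), MeOH (2 equiv), degassed THF, 10 °C, hν (Pyrex, 310–350 nm), B2pin2 (1.2 equiv) by syringe pump over 12 h; then dark, NaBO3·4H2O, THF/H2O, rt
Reagents that add atoms: bis(pinacolato)diboron, CC1(C)OB(OC1(C)C)B1OC(C)(C)C(C)(C)O1 (B of 15); sodium perborate, [Na+].[Na+].O[B-]1(O)OO[B-](O)(O)OO1 (O at C3 of 16; water of crystallisation not shown)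
Why: Proposed new method: L*Cu–Bpin (from CuOt-Bu and B2pin2) adds syn across C3=C4 of 13 with boron at C3 and copper at the benzylic C4, methanol protonates the C4–Cu bond to give 15, and perborate then replaces C3–B by C3–O with retention, while light absorbed only by the 2H-chromene chromophore keeps breaking O1–C2 of unreacted 13 to give the achiral o-quinone methide 14. The closest known reaction types are the Cu/bisphosphine protoboration of racemic 2-aryl-2H-chromenes run as a simple kinetic resolution and the photochromic ring opening that racemises 2H-chromenes; only their operation in one flask is new. Ring C is reclosed from 14 by thermal disrotatory oxa-6π electrocyclisation (O1–C2 bond) on either face, which is what racemises C2, and no other ring is formed. C2 is controlled by the ligand, which lets only (2S)-13 react at a useful rate (this is the enantiomer with the C2 geometry of the target; the descriptor becomes R once C3 bears oxygen), and C3 is controlled by delivery of boron to the ring face anti to the C2 aryl group, the face the ligand also prefers in the matched pair, hence 2,3-trans. The step needs chemoselectivity for C3=C4 over the prenyl alkene and boron at C3, both secured by the nucleophilic Cu–B reagent, which adds only to the aryl-conjugated alkene and places copper at the benzylic carbon, and it needs a configurationally stable product, secured because 15 has lost the C3=C4 link of the oxa-triene and neither absorbs nor opens. Slow addition of B2pin2 should keep borylation slower than racemisation, and unimolecular reclosure of 14, whose electrophilicity is damped by the C5-OMe and C7-OSi donors (a doubly vinylogous ester), should outrun bimolecular capture by methanol, alkoxide or Cu–B at the low concentrations used.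

**Step 9**
Reactants: 16 (2R,3S)-5-methoxy-8-(3-methylbut-2-en-1-yl)-7-(triisopropylsilyloxy)-2-[4-(triisopropylsilyloxy)phenyl]chroman-3-ol
Product: 17 8-prenylafzelechin 5-methyl ether, (2R,3S)-2-(4-hydroxyphenyl)-5-methoxy-8-(3-methylbut-2-en-1-yl)chroman-3,7-diol
Conditions: TBAF (2.4 equiv), AcOH (2.4 equiv), THF, 0 °C, argon
Reagents that add atoms: none
Why: Fluoride-induced cleavage of both aryl silyl ethers, buffered with acetic acid so that no free 4'-phenoxide can open ring C to a p-quinone methide and epimerise C2, leaves the alkene, the methyl ether and both stereocentres untouched.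

**Compound list**
1 | 5-methoxyresorcinol | COc1cc(O)cc(O)c1 | starting material
2 | 1-methoxy-3,5-bis(methoxymethoxy)benzene | COCOc1cc(OC)cc(OCOC)c1 | intermediate
3 | prenyl bromide | CC(C)=CCBr | starting material
4 | [4-methoxy-2,6-bis(methoxymethoxy)phenyl]lithium (not isolated) | [Li]c1c(OCOC)cc(OC)cc1OCOC | intermediate
5 | 5-methoxy-1,3-bis(methoxymethoxy)-2-(3-methylbut-2-en-1-yl)benzene | COCOc1cc(OC)cc(OCOC)c1CC=C(C)C | intermediate
6 | 5-methoxy-2-(3-methylbut-2-en-1-yl)benzene-1,3-diol | COc1cc(O)c(CC=C(C)C)c(O)c1 | intermediate
7 | 4-hydroxybenzaldehyde | O=Cc1ccc(O)cc1 | starting material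
8 | 4-(triisopropylsilyloxy)benzaldehyde | O=Cc1ccc(O[Si](C(C)C)(C(C)C)C(C)C)cc1 | intermediate
9 | (triphenylphosphoranylidene)acetaldehyde | O=CC=P(c1ccccc1)(c1ccccc1)c1ccccc1 | starting material
10 | (E)-3-[4-(triisopropylsilyloxy)phenyl]prop-2-enal | O=C/C=C/c1ccc(O[Si](C(C)C)(C(C)C)C(C)C)cc1 | intermediate
11 | 7-hydroxy o-quinone methide, achiral, geometry at C4a=C4 mobile (not isolated) | COC1=CC(O)=C(CC=C(C)C)C(=O)C1=C/C=C/c1ccc(O[Si](C(C)C)(C(C)C)C(C)C)cc1 | intermediate
12 | (±)-5-methoxy-8-prenyl-2-[4-(triisopropylsilyloxy)phenyl]-2H-chromen-7-ol | COc1cc(O)c(CC=C(C)C)c2c1C=CC(c1ccc(O[Si](C(C)C)(C(C)C)C(C)C)cc1)O2 | intermediate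
13 | (±)-5-methoxy-8-prenyl-7-(triisopropylsilyloxy)-2-[4-(triisopropylsilyloxy)phenyl]-2H-chromene | COc1cc(O[Si](C(C)C)(C(C)C)C(C)C)c(CC=C(C)C)c2c1C=CC(c1ccc(O[Si](C(C)C)(C(C)C)C(C)C)cc1)O2 | intermediate
14 | ring-opened bis-TIPS o-quinone methide, achiral, mixture of geometric isomers (not isolated) | COC1=CC(O[Si](C(C)C)(C(C)C)C(C)C)=C(CC=C(C)C)C(=O)C1=CC=Cc1ccc(O[Si](C(C)C)(C(C)C)C(C)C)cc1 | intermediate
15 | 2,3-trans-3-(pinacolatoboryl)flavan, CIP (2S,3S), same spatial arrangement as the target (not isolated) | COc1cc(O[Si](C(C)C)(C(C)C)C(C)C)c(CC=C(C)C)c2c1C[C@H](B3OC(C)(C)C(C)(C)O3)[C@@H](c1ccc(O[Si](C(C)C)(C(C)C)C(C)C)cc1)O2 | intermediate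
16 | (2R,3S)-5-methoxy-8-prenyl-7-(triisopropylsilyloxy)-2-[4-(triisopropylsilyloxy)phenyl]chroman-3-ol | COc1cc(O[Si](C(C)C)(C(C)C)C(C)C)c(CC=C(C)C)c2c1C[C@H](O)[C@@H](c1ccc(O[Si](C(C)C)(C(C)C)C(C)C)cc1)O2 | intermediate
17 | 8-prenylafzelechin 5-methyl ether, (2R,3S) | COc1cc(O)c(CC=C(C)C)c2c1C[C@H](O)[C@@H](c1ccc(O)cc1)O2 | target

**Total step count:** 9. **Longest linear sequence:** 7 (steps 1, 2, 3, 6, 7, 8, 9).

**Steps most likely to fail**

1. **Step 8 (Proposed new method).**
   - What may go wrong: racemisation may be too slow relative to borylation, so that the slow enantiomer is drawn in and the enantiomeric purity erodes. The ring-opened form may be intercepted by methanol, alkoxide or Cu–B. The copper catalyst may be deactivated by light.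
   - Fallback (known chemistry, the two manifolds kept apart): starting from (±)-13, the borylation is run in the dark with about half an equivalent of B2pin2 as a plain kinetic resolution and then oxidised with perborate. Alcohol 16 is separated by chromatography from the unreacted (2R)-configured flav-3-ene F1. F1 alone is then irradiated in degassed cyclohexane, free of copper, boron and alcohol, which returns (±)-13 for the next cycle. The route is rejoined at 16.

2. **Step 6.**
   - What may go wrong: the arene may attack the enal in conjugate (1,4) fashion. The new chromene may be captured under acid by a second resorcinol molecule. A second annulation may occur on the 7-OH side.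
   - Fallback: starting from 5 and 10, a second directed ortho-metalation of 5 (n-BuLi, THF, 0 °C) gives the aryllithium F2; the two remaining ring C–H are equivalent, each flanked by OMOM and OMe. F2 adds 1,2 to enal 10 to give the racemic allylic alcohol F3. Mild acid (PPTS, MeOH, 50 °C) ionises the doubly activated carbinol, the ortho oxygen closes ring C with loss of its MOM group, and the remaining MOM group is cleaved. The route is rejoined at 12.

3. **Step 3.**
   - What may go wrong: acid-induced addition of a flanking phenol to the prenyl alkene (chroman formation) may compete with acetal cleavage.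
   - Fallback: the protecting groups are avoided altogether. Starting from 1, a direct ortho C-allylation with 3-methylbut-2-en-1-ol on acidic alumina (1,2-dichloroethane, reflux) is carried out and the 2-prenyl isomer is separated from the 4-prenyl isomer by chromatography. This replaces steps 1–3, and the route is rejoined at 6.

**Further compounds**
F1 | step 8 | (2R)-5-methoxy-8-prenyl-7-(triisopropylsilyloxy)-2-[4-(triisopropylsilyloxy)phenyl]-2H-chromene | COc1cc(O[Si](C(C)C)(C(C)C)C(C)C)c(CC=C(C)C)c2c1C=C[C@H](c1ccc(O[Si](C(C)C)(C(C)C)C(C)C)cc1)O2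
F2 | step 6 | [6-methoxy-2,4-bis(methoxymethoxy)-3-(3-methylbut-2-en-1-yl)phenyl]lithium | [Li]c1c(OC)cc(OCOC)c(CC=C(C)C)c1OCOC
F3 | step 6 | (±)-(E)-1-[6-methoxy-2,4-bis(methoxymethoxy)-3-(3-methylbut-2-en-1-yl)phenyl]-3-[4-(triisopropylsilyloxy)phenyl]prop-2-en-1-ol | COCOc1cc(OC)c(C(O)/C=C/c2ccc(O[Si](C(C)C)(C(C)C)C(C)C)cc2)c(OCOC)c1CC=C(C)C
F0 | step 3 | none | none
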